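## Retrosynthetic overview

1. The target comes from its tri-O-benzyl ether by global hydrogenolysis; no stereocentre is touched.
2. The 2S centre of ring C comes from a rhodium-catalysed asymmetric 1,4-addition of 4-(benzyloxy)phenylboronic acid to a 5,7-bis(benzyloxy)-6-(piperidinyl)chromone.
3. The chromone (the only ring built in the route) comes from an enaminone of an ortho-(methoxymethoxy)acetophenone, made by directed ortho-lithiation and acetylation. The ring oxygen is the phenol para to the piperidine, singled out earlier by a bulky silyl group.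
4. The N-methyl group comes from LiAlH4 reduction of an N-Boc group; the protecting-group pattern is built on N-Boc-2-(2,4,6-trihydroxyphenyl)piperidine.
5. The aryl–piperidine bond and the 2R centre come from a new chiral-phosphoric-acid-catalysed aza-Friedel–Crafts reaction of phloroglucinol with an N-Boc ene-carbamate. Ring order: ring A and the piperidine are bought intact and joined first, ring C is closed in step 8, ring B is attached in step 9.

Assumption: simple reagents that deliver a protecting group or a one-carbon unit are given by name and SMILES on their own line and carry no compound number; compound 2, TRIP and (S)-MeO-F12-BIPHEP are taken as purchasable.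

## Route

Step 1
Reactants: 1 phloroglucinol (benzene-1,3,5-triol) + 2 tert-butyl 3,4-dihydro-2H-pyridine-1-carboxylate
Product: 4 tert-butyl (2R)-2-(2,4,6-trihydroxyphenyl)piperidine-1-carboxylate, via N-Boc-iminium phosphate ion pair 3 (not isolated)
Conditions: TRIP [3,3'-bis(2,4,6-triisopropylphenyl)-1,1'-binaphthyl-2,2'-diyl hydrogen phosphate] 5 mol % (the enantiomer that delivers the 2R configuration), 1 (3 equiv), 2 added over 6 h, t-BuOMe/EtOAc 4:1, 4 Å MS, −30 °C
Reagents that add atoms: none
Why: Proposed new method: a chiral-phosphoric-acid-catalysed enantioselective aza-Friedel–Crafts (phenolic Mannich) amidoalkylation in which the acid protonates the ene-carbamate at its β-carbon to give the N-Boc-iminium 3 as a contact ion pair, the phosphate oxygen at the same time hydrogen-bonds a phenolic OH of 1 so that the ortho carbon is delivered to the Si face of the iminium carbon inside the triisopropylphenyl pocket (any O-adduct reverts under the acid), and rearomatisation gives 2R-configured 4 while the non-basic carbamate product lets the acid turn over and the threefold symmetry of 1 leaves no regiochemical question; the closest known reaction type is the Brønsted-acid-catalysed asymmetric Friedel–Crafts reaction of indoles and naphthols with ene-carbamates and N-acyl imines.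

Step 2
Reactants: 4 tert-butyl (2R)-2-(2,4,6-trihydroxyphenyl)piperidine-1-carboxylate
Product: 5 tert-butyl (2R)-2-{2,6-dihydroxy-4-[tri(propan-2-yl)silyloxy]phenyl}piperidine-1-carboxylate
Conditions: TIPSCl (1.05 equiv), imidazole (2.2 equiv), DMF, −20 → 0 °C
Reagents that add atoms: chlorotri(propan-2-yl)silane (TIPSCl), CC(C)[Si](Cl)(C(C)C)C(C)C
Why: Sterically controlled O-silylation: the bulky silyl chloride takes only the phenol with two unsubstituted neighbours, because the two ortho phenols are shielded by the N-Boc-piperidinyl group and hydrogen-bonded to its carbonyl.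

Step 3
Reactants: 5 tert-butyl (2R)-2-{2,6-dihydroxy-4-[tri(propan-2-yl)silyloxy]phenyl}piperidine-1-carboxylate
Product: 6 tert-butyl (2R)-2-{2,6-bis(benzyloxy)-4-[tri(propan-2-yl)silyloxy]phenyl}piperidine-1-carboxylate
Conditions: BnBr (2.5 equiv), K2CO3 (3 equiv), acetone, 56 °C
Reagents that add atoms: benzyl bromide, BrCc1ccccc1
Why: Williamson ether synthesis on the two remaining phenols under carbonate in acetone, which leaves the aryl silyl ether and the Boc group intact.

Step 4
Reactants: 6 tert-butyl (2R)-2-{2,6-bis(benzyloxy)-4-[tri(propan-2-yl)silyloxy]phenyl}piperidine-1-carboxylate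
Product: 8 tert-butyl (2R)-2-[2,6-bis(benzyloxy)-4-(methoxymethoxy)phenyl]piperidine-1-carboxylate, via tetrabutylammonium phenoxide 7 (not isolated)
Conditions: Bu4NF (1.05 equiv), THF, 0 °C; then MOMCl (2 equiv), 0 °C → rt
Reagents that add atoms: chloromethyl methyl ether (MOMCl), COCCl
Why: Fluoride cleaves the Si–O bond and the resulting phenoxide is alkylated in the same flask (Williamson), which swaps the silyl group for the MOM group that later directs lithiation and unmasks the ring oxygen under acid.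

Step 5
Reactants: 8 tert-butyl (2R)-2-[2,6-bis(benzyloxy)-4-(methoxymethoxy)phenyl]piperidine-1-carboxylate
Product: 9 (2R)-2-[2,6-bis(benzyloxy)-4-(methoxymethoxy)phenyl]-1-methylpiperidine
Conditions: LiAlH4 (4 equiv), THF, 66 °C; then H2O
Reagents that add atoms: none
Why: Hydride reduction of the carbamate to the N-methyl amine (via the formamide), with the benzyl and MOM ethers inert and no bond to the stereocentre broken.

Step 6
Reactants: 9 (2R)-2-[2,6-bis(benzyloxy)-4-(methoxymethoxy)phenyl]-1-methylpiperidine + 10 N-methoxy-N-methylacetamide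
Product: 12 1-{2,4-bis(benzyloxy)-6-(methoxymethoxy)-3-[(2R)-1-methylpiperidin-2-yl]phenyl}ethan-1-one, via aryllithium 11 (not isolated)
Conditions: n-BuLi (1.3 equiv), TMEDA (1.3 equiv), THF, −20 → 0 °C; then 10 (2 equiv), −78 → 0 °C; then H2O
Reagents that add atoms: none
Why: Directed ortho-metalation at the carbon between the MOM ether and a benzyl ether (the two such carbons are interconverted by rotation about the aryl–piperidine bond, so one constitution results), followed by Weinreb ketone synthesis, which stops at the ketone.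

Step 7
Reactants: 12 1-{2,4-bis(benzyloxy)-6-(methoxymethoxy)-3-[(2R)-1-methylpiperidin-2-yl]phenyl}ethan-1-one
Product: 13 (2E)-1-{2,4-bis(benzyloxy)-6-(methoxymethoxy)-3-[(2R)-1-methylpiperidin-2-yl]phenyl}-3-(dimethylamino)prop-2-en-1-one
Conditions: Me2NCH(OMe)2 (5 equiv), toluene, 110 °C
Reagents that add atoms: N,N-dimethylformamide dimethyl acetal, COC(OC)N(C)C
Why: Condensation of the methyl ketone with the amide acetal gives the E-enaminone (enaminone formation), the standard one-carbon homologation for chromone synthesis.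

Step 8
Reactants: 13 (2E)-1-{2,4-bis(benzyloxy)-6-(methoxymethoxy)-3-[(2R)-1-methylpiperidin-2-yl]phenyl}-3-(dimethylamino)prop-2-en-1-one
Product: 15 5,7-bis(benzyloxy)-6-[(2R)-1-methylpiperidin-2-yl]-4H-chromen-4-one, via hydroxy-enaminone 14 (not isolated)
Conditions: HCl (3 M in MeOH), 40 °C; then aq. NaHCO3
Reagents that add atoms: none
Why: Acid methanolysis removes the MOM group and the liberated phenol, the only free OH, adds to the enaminone and expels dimethylamine (addition–elimination cyclisation), so the ring oxygen is fixed para to the piperidine.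

Step 9
Reactants: 15 5,7-bis(benzyloxy)-6-[(2R)-1-methylpiperidin-2-yl]-4H-chromen-4-one + 16 4-(benzyloxy)phenylboronic acid
Product: 17 (2S)-5,7-bis(benzyloxy)-2-[4-(benzyloxy)phenyl]-6-[(2R)-1-methylpiperidin-2-yl]-2,3-dihydro-4H-chromen-4-one
Conditions: [Rh(OH)(cod)]2 (cod = cycloocta-1,5-diene) 2.5 mol %, (S)-MeO-F12-BIPHEP [(S)-6,6'-dimethoxy-2,2'-bis[bis(3,4,5-trifluorophenyl)phosphino]-1,1'-biphenyl] 5.5 mol %, 16 (3 equiv), toluene/H2O 10:1, 40 °C
Reagents that add atoms: none
Why: Hayashi–Miyaura rhodium-catalysed asymmetric 1,4-addition, in which the aryl–rhodium species adds to C2 of the chromone on the face selected by the (S)-biaryl bisphosphine (the same facial sense that gives (S)-3-arylcyclohexanones from cyclic enones) and water protonates the rhodium enolate, so the 2S centre is set under catalyst control independent of the remote piperidine centre.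

Step 10
Reactants: 17 (2S)-5,7-bis(benzyloxy)-2-[4-(benzyloxy)phenyl]-6-[(2R)-1-methylpiperidin-2-yl]-2,3-dihydro-4H-chromen-4-one
Product: 18 (2S)-5,7-dihydroxy-2-(4-hydroxyphenyl)-6-[(2R)-1-methylpiperidin-2-yl]-2,3-dihydro-4H-chromen-4-one (CNP0146489.2)
Conditions: H2 (1 atm), 10 % Pd/C, EtOAc/MeOH/AcOH 10:10:1, rt; then aq. NaHCO3
Reagents that add atoms: none
Why: Catalytic hydrogenolysis cleaves the three benzyl ethers, and the acetic acid keeps the amine protonated so that it neither poisons the catalyst nor opens the chromanone ring by base catalysis, leaving both stereocentres untouched.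

## Compound list

1 | phloroglucinol (benzene-1,3,5-triol) | Oc1cc(O)cc(O)c1 | starting material
2 | tert-butyl 3,4-dihydro-2H-pyridine-1-carboxylate | CC(C)(C)OC(=O)N1CCCC=C1 | starting material
3 | 1-(tert-butoxycarbonyl)-2,3,4,5-tetrahydropyridin-1-ium, ion-paired with the phosphate of the catalyst (cation shown) | CC(C)(C)OC(=O)[N+]1=CCCCC1 | intermediate
4 | tert-butyl (2R)-2-(2,4,6-trihydroxyphenyl)piperidine-1-carboxylate | CC(C)(C)OC(=O)N1CCCC[C@@H]1c1c(O)cc(O)cc1O | intermediate
5 | tert-butyl (2R)-2-{2,6-dihydroxy-4-[tri(propan-2-yl)silyloxy]phenyl}piperidine-1-carboxylate | CC(C)(C)OC(=O)N1CCCC[C@@H]1c1c(O)cc(O[Si](C(C)C)(C(C)C)C(C)C)cc1O | intermediate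
6 | tert-butyl (2R)-2-{2,6-bis(benzyloxy)-4-[tri(propan-2-yl)silyloxy]phenyl}piperidine-1-carboxylate | CC(C)(C)OC(=O)N1CCCC[C@@H]1c1c(OCc2ccccc2)cc(O[Si](C(C)C)(C(C)C)C(C)C)cc1OCc1ccccc1 | intermediate
7 | tetrabutylammonium 3,5-bis(benzyloxy)-4-[(2R)-1-(tert-butoxycarbonyl)piperidin-2-yl]phenoxide | CC(C)(C)OC(=O)N1CCCC[C@@H]1c1c(OCc2ccccc2)cc([O-])cc1OCc1ccccc1.CCCC[N+](CCCC)(CCCC)CCCC | intermediate
8 | tert-butyl (2R)-2-[2,6-bis(benzyloxy)-4-(methoxymethoxy)phenyl]piperidine-1-carboxylate | CC(C)(C)OC(=O)N1CCCC[C@@H]1c1c(OCc2ccccc2)cc(OCOC)cc1OCc1ccccc1 | intermediate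
9 | (2R)-2-[2,6-bis(benzyloxy)-4-(methoxymethoxy)phenyl]-1-methylpiperidine | CN1CCCC[C@@H]1c1c(OCc2ccccc2)cc(OCOC)cc1OCc1ccccc1 | intermediate
10 | N-methoxy-N-methylacetamide | CC(=O)N(C)OC | starting material
11 | {2,4-bis(benzyloxy)-6-(methoxymethoxy)-3-[(2R)-1-methylpiperidin-2-yl]phenyl}lithium | CN1CCCC[C@@H]1c1c(OCc2ccccc2)cc(OCOC)c([Li])c1OCc1ccccc1 | intermediate
12 | 1-{2,4-bis(benzyloxy)-6-(methoxymethoxy)-3-[(2R)-1-methylpiperidin-2-yl]phenyl}ethan-1-one | CN1CCCC[C@@H]1c1c(OCc2ccccc2)cc(OCOC)c(C(C)=O)c1OCc1ccccc1 | intermediate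
13 | (2E)-1-{2,4-bis(benzyloxy)-6-(methoxymethoxy)-3-[(2R)-1-methylpiperidin-2-yl]phenyl}-3-(dimethylamino)prop-2-en-1-one | CN1CCCC[C@@H]1c1c(OCc2ccccc2)cc(OCOC)c(C(=O)/C=C/N(C)C)c1OCc1ccccc1 | intermediate
14 | (2E)-1-{2,4-bis(benzyloxy)-6-hydroxy-3-[(2R)-1-methylpiperidin-2-yl]phenyl}-3-(dimethylamino)prop-2-en-1-one | CN1CCCC[C@@H]1c1c(OCc2ccccc2)cc(O)c(C(=O)/C=C/N(C)C)c1OCc1ccccc1 | intermediate
15 | 5,7-bis(benzyloxy)-6-[(2R)-1-methylpiperidin-2-yl]-4H-chromen-4-one | CN1CCCC[C@@H]1c1c(OCc2ccccc2)cc2occc(=O)c2c1OCc1ccccc1 | intermediate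
16 | 4-(benzyloxy)phenylboronic acid | OB(O)c1ccc(OCc2ccccc2)cc1 | starting material
17 | (2S)-5,7-bis(benzyloxy)-2-[4-(benzyloxy)phenyl]-6-[(2R)-1-methylpiperidin-2-yl]-2,3-dihydro-4H-chromen-4-one | CN1CCCC[C@@H]1c1c(OCc3ccccc3)cc2c(c1OCc1ccccc1)C(=O)C[C@@H](c1ccc(OCc3ccccc3)cc1)O2 | intermediate
18 | (2S)-5,7-dihydroxy-2-(4-hydroxyphenyl)-6-[(2R)-1-methylpiperidin-2-yl]-2,3-dihydro-4H-chromen-4-one | CN1CCCC[C@@H]1c1c(O)cc2c(c1O)C(=O)C[C@@H](c1ccc(O)cc1)O2 | target

## Step count and risks

Total step count: 10. Longest linear sequence: 10 steps (1 and 2 to 18).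

The three steps most likely to fail:

**Step 1 (the proposed new reaction).** The risks are a racemic acid-promoted background reaction, self-condensation of the ene-carbamate and double alkylation of 1. The fallback uses known chemistry, sets out from 1 and 2 and comes back to the route at 4. The classical achiral-acid N-acyliminium amidoalkylation of phenols (diphenyl hydrogen phosphate 10 mol %, EtOAc, 0 °C, 1 in threefold excess) gives racemic tert-butyl 2-(2,4,6-trihydroxyphenyl)piperidine-1-carboxylate F1. Its enantiomers are separated by preparative supercritical-fluid chromatography on an amylose tris(3,5-dimethylphenylcarbamate) phase. The 2R enantiomer is 4 and enters step 2, so stereocontrol comes from resolution instead of asymmetric catalysis.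

**Step 6 (ortho-lithiation and acetylation).** The risks are competing deprotonation of the benzylic ether CH2 groups (Wittig rearrangement) and proton transfer from the amide to the aryllithium. The fallback replaces carbanion chemistry by phenol-directed electrophilic substitution; it sets out from 9 and comes back to the route at 14, which is closed to 15 with HCl as in step 8.
- Methanolic HCl at rt removes the MOM group of 9 to give 3,5-bis(benzyloxy)-4-[(2R)-1-methylpiperidin-2-yl]phenol F2.
- Magnesium-mediated ortho-formylation (MgCl2, Et3N, paraformaldehyde, MeCN, 80 °C) at either of the two equivalent ortho positions gives 2,4-bis(benzyloxy)-6-hydroxy-3-[(2R)-1-methylpiperidin-2-yl]benzaldehyde F3.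
- MeMgBr (3 equiv, THF, 0 °C) gives 1-{2,4-bis(benzyloxy)-6-hydroxy-3-[(2R)-1-methylpiperidin-2-yl]phenyl}ethan-1-ol F4 as a mixture of carbinol epimers.
- MnO2 (CH2Cl2, rt) oxidises this to 1-{2,4-bis(benzyloxy)-6-hydroxy-3-[(2R)-1-methylpiperidin-2-yl]phenyl}ethan-1-one F5.
- Me2NCH(OMe)2 (toluene, 90 °C) converts F5 into the hydroxy-enaminone 14.

**Step 9 (asymmetric conjugate arylation).** The risks are low conversion of the electron-rich, hindered chromone, ring-opening of the rhodium enolate to a chalcone, and an unexpected facial sense. The fallback builds C2 by oxa-Michael ring closure instead of conjugate arylation; it sets out from 12 and comes back to the route at 17.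
- Claisen–Schmidt condensation of 12 with 4-(benzyloxy)benzaldehyde (KOH, EtOH, rt) gives (2E)-1-{2,4-bis(benzyloxy)-6-(methoxymethoxy)-3-[(2R)-1-methylpiperidin-2-yl]phenyl}-3-[4-(benzyloxy)phenyl]prop-2-en-1-one F6.
- Methanolic HCl at rt removes the MOM group to give (2E)-1-{2,4-bis(benzyloxy)-6-hydroxy-3-[(2R)-1-methylpiperidin-2-yl]phenyl}-3-[4-(benzyloxy)phenyl]prop-2-en-1-one F7.
- NaOAc in refluxing EtOH closes the ring to give 17 together with its C2 epimer (2R)-5,7-bis(benzyloxy)-2-[4-(benzyloxy)phenyl]-6-[(2R)-1-methylpiperidin-2-yl]-2,3-dihydro-4H-chromen-4-one F8.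
- The two diastereomers are separated by preparative HPLC, and F8 is recycled by resubmitting it to NaOAc/EtOH, which re-equilibrates it with 17 through F7.

## Further compounds

F1 | step 1 | racemic tert-butyl 2-(2,4,6-trihydroxyphenyl)piperidine-1-carboxylate | CC(C)(C)OC(=O)N1CCCCC1c1c(O)cc(O)cc1O
F2 | step 6 | 3,5-bis(benzyloxy)-4-[(2R)-1-methylpiperidin-2-yl]phenol | CN1CCCC[C@@H]1c1c(OCc2ccccc2)cc(O)cc1OCc1ccccc1
F3 | step 6 | 2,4-bis(benzyloxy)-6-hydroxy-3-[(2R)-1-methylpiperidin-2-yl]benzaldehyde | CN1CCCC[C@@H]1c1c(OCc2ccccc2)cc(O)c(C=O)c1OCc1ccccc1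
F4 | step 6 | 1-{2,4-bis(benzyloxy)-6-hydroxy-3-[(2R)-1-methylpiperidin-2-yl]phenyl}ethan-1-ol (both carbinol epimers) | CN1CCCC[C@@H]1c1c(OCc2ccccc2)cc(O)c(C(C)O)c1OCc1ccccc1
F5 | step 6 | 1-{2,4-bis(benzyloxy)-6-hydroxy-3-[(2R)-1-methylpiperidin-2-yl]phenyl}ethan-1-one | CN1CCCC[C@@H]1c1c(OCc2ccccc2)cc(O)c(C(C)=O)c1OCc1ccccc1
F6 | step 9 | (2E)-1-{2,4-bis(benzyloxy)-6-(methoxymethoxy)-3-[(2R)-1-methylpiperidin-2-yl]phenyl}-3-[4-(benzyloxy)phenyl]prop-2-en-1-one | CN1CCCC[C@@H]1c1c(OCc2ccccc2)cc(OCOC)c(C(=O)/C=C/c2ccc(OCc3ccccc3)cc2)c1OCc1ccccc1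
F7 | step 9 | (2E)-1-{2,4-bis(benzyloxy)-6-hydroxy-3-[(2R)-1-methylpiperidin-2-yl]phenyl}-3-[4-(benzyloxy)phenyl]prop-2-en-1-one | CN1CCCC[C@@H]1c1c(OCc2ccccc2)cc(O)c(C(=O)/C=C/c2ccc(OCc3ccccc3)cc2)c1OCc1ccccc1
F8 | step 9 | (2R)-5,7-bis(benzyloxy)-2-[4-(benzyloxy)phenyl]-6-[(2R)-1-methylpiperidin-2-yl]-2,3-dihydro-4H-chromen-4-one | CN1CCCC[C@@H]1c1c(OCc3ccccc3)cc2c(c1OCc1ccccc1)C(=O)C[C@H](c1ccc(OCc3ccccc3)cc1)O2
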